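**Strategy.** Everything rests on the acyloin unit of ring B: the tertiary carbinol C7 and the ketone C8 (eremophilane numbering) are joined in the ring-closing step. A chiral triazolylidene converts the aldehyde carbon C8 of a keto aldehyde into an acyl anion equivalent that adds to the C7 ketone (intramolecular crossed benzoin reaction). This closes ring B, sets the C7 quaternary carbinol with its complete three-carbon side chain and, after loss of the C10 hydroxyl in the same flask, gives the 1,9-dien-8-one. The precursor is a ring A cyclohexenol with a 2-oxoethyl arm on C10 and a hydroxymethyl vinyl ketone arm on quaternary C5, assembled by conjugate addition and enolate alkylation of a 4-silyloxycyclohexenone.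

Key step: step 11

Remark on numbering: eremophilane numbering is used (ring A: C1, C2, C3, C4, C5, C10; ring B: C5 to C10; C11 on C7 carries C12 (=CH2) and C13 (CH2O); methyl C14 on C5, methyl C15 on C4). Read from the SMILES, the target is 3S,4S,5S,7S in the core and 6R in the dienoate.
Remark on C10: compounds 13, 16, 17 and 18 are carried as mixtures of epimers at the C10 carbinol (written without configuration there), because C10 becomes sp2 in step 11.
Remark on the carbene: the triazolium salt is used as one antipode, whichever proves matched with the substrate bias at C7; both are commercial.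

Step 1
Reactants: 1 1,4-dioxaspiro[4.5]dec-6-en-8-one
Product: 2 (8S)-1,4-dioxaspiro[4.5]dec-6-en-8-ol
Conditions: RuCl(p-cymene)[(S,S)-TsDPEN] (1 mol %), HCO2Na, n-Bu4NCl, CH2Cl2/H2O, rt
Reagents that add atoms: none
Why: Asymmetric transfer hydrogenation delivers hydride only to the carbonyl of the enone, and the CH/π contact between the arene ligand and the alkenyl flank should fix the new carbinol (future C3) as S.

Step 2
Reactants: 2 (8S)-1,4-dioxaspiro[4.5]dec-6-en-8-ol
Product: 3 tert-butyl[(8S)-1,4-dioxaspiro[4.5]dec-6-en-8-yloxy]dimethylsilane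
Conditions: TBSCl, imidazole, DMF, rt
Reagents that add atoms: tert-butylchlorodimethylsilane, CC(C)(C)[Si](C)(C)Cl
Why: Silyl ether formation on the secondary allylic alcohol protects the future C3 oxygen for the organometallic steps without touching the stereocentre.

Step 3
Reactants: 3 tert-butyl[(8S)-1,4-dioxaspiro[4.5]dec-6-en-8-yloxy]dimethylsilane
Product: 4 (4S)-4-[(tert-butyldimethylsilyl)oxy]cyclohex-2-en-1-one
Conditions: montmorillonite K10 (moist), CH2Cl2, rt
Reagents that add atoms: water, O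
Why: Mild solid-acid ketal hydrolysis releases the ketone as a γ-silyloxy enone under conditions that should avoid elimination or racemisation of the allylic silyl ether.

Step 4
Reactants: 4 (4S)-4-[(tert-butyldimethylsilyl)oxy]cyclohex-2-en-1-one
Product: 5 (4S)-4-[(tert-butyldimethylsilyl)oxy]-2-iodocyclohex-2-en-1-one
Conditions: I2, pyridine/CH2Cl2 (1:1), 0 °C to rt
Reagents that add atoms: iodine, II
Why: α-Iodination of the enone by the pyridine-mediated addition–iodination–elimination sequence (Baylis–Hillman-type) puts a handle on the future C5 without affecting C3.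

Step 5
Reactants: 5 (4S)-4-[(tert-butyldimethylsilyl)oxy]-2-iodocyclohex-2-en-1-one
Product: 6 (4S)-4-[(tert-butyldimethylsilyl)oxy]-2-methylcyclohex-2-en-1-one
Conditions: Me4Sn, Pd2(dba)3 (3 mol %), AsPh3, CuCl (10 mol %), NMP, 50 °C
Reagents that add atoms: tetramethylstannane, C[Sn](C)(C)C
Why: Stille cross-coupling of the 2-iodoenone with tetramethylstannane installs the C14 methyl under neutral conditions, so the base-sensitive γ-silyloxy enone is not exposed to base.

Step 6
Reactants: 6 (4S)-4-[(tert-butyldimethylsilyl)oxy]-2-methylcyclohex-2-en-1-one; 7 2-bromo-N-methoxy-N-methylacetamide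
Product: 9 2-[(1S,2S,3S)-3-[(tert-butyldimethylsilyl)oxy]-1,2-dimethyl-6-oxocyclohexyl]-N-methoxy-N-methylacetamide, via lithium enolate 8 (not isolated)
Conditions: MeLi (2 equiv), CuBr·SMe2, Et2O, −78 to −20 °C; then 7, HMPA, THF, −20 °C to rt
Reagents that add atoms: lithium dimethylcuprate (methyl group), [Li+].C[Cu-]C
Why: In this conjugate addition–enolate alkylation the cuprate adds anti to the C3 silyloxy group (sets C4) and the regiodefined enolate 8 is alkylated anti to the new C4 methyl, which sets the C5 quaternary centre with the two methyls cis and the acetamide arm trans to the C4 methyl.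

Step 7
Reactants: 9 2-[(1S,2S,3S)-3-[(tert-butyldimethylsilyl)oxy]-1,2-dimethyl-6-oxocyclohexyl]-N-methoxy-N-methylacetamide
Product: 11 2-[(1S,2S,3S)-3-[(tert-butyldimethylsilyl)oxy]-1,2-dimethyl-6-oxocyclohex-4-en-1-yl]-N-methoxy-N-methylacetamide, via trimethylsilyl enol ether 10 (not isolated)
Conditions: LiN(i-Pr)2, THF, −78 °C; TMSCl; then Pd(OAc)2 (10 mol %), O2 (1 atm), DMSO, rt
Reagents that add atoms: none
Why: Saegusa–Ito oxidation; enolisation is possible only toward C1 because C5 is quaternary, so the silyl enol ether is dehydrogenated regiospecifically to the C1–C2 enone and no stereocentre is touched.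

Step 8
Reactants: 11 2-[(1S,2S,3S)-3-[(tert-butyldimethylsilyl)oxy]-1,2-dimethyl-6-oxocyclohex-4-en-1-yl]-N-methoxy-N-methylacetamide; 12 3-bromoprop-1-ene (allyl bromide)
Product: 13 2-[(1S,5S,6S)-5-[(tert-butyldimethylsilyl)oxy]-2-hydroxy-1,6-dimethyl-2-(prop-2-en-1-yl)cyclohex-3-en-1-yl]-N-methoxy-N-methylacetamide (both C10 epimers)
Conditions: indium powder, THF/H2O (1:1), rt
Reagents that add atoms: none
Why: Barbier allylation with allylindium adds 1,2 to the enone carbonyl and leaves the Weinreb amide and silyl ether intact; the new C10 carbinol forms as an epimer mixture, which is irrelevant because C10 is planarised in step 11.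

Step 9
Reactants: 13 the C10 allyl carbinol Weinreb amide; 14 2-bromoprop-2-en-1-ol
Product: 16 1-[(1S,5S,6S)-5-[(tert-butyldimethylsilyl)oxy]-2-hydroxy-1,6-dimethyl-2-(prop-2-en-1-yl)cyclohex-3-en-1-yl]-3-(hydroxymethyl)but-3-en-2-one (both C10 epimers), via dilithio reagent 15 (not isolated)
Conditions: 14, t-BuLi (3 equiv), Et2O, −78 to 0 °C; then 13, THF, −78 to 0 °C; aq NH4Cl
Reagents that add atoms: none
Why: Weinreb ketone synthesis; bromine–lithium exchange gives the O,2-dilithio derivative of allyl alcohol, whose vinyl carbon adds once to the amide because the chelated tetrahedral adduct survives until work-up, releasing the hydroxymethyl vinyl ketone with C11, C12 and C13 in place.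

Step 10
Reactants: 16 the hydroxymethyl vinyl ketone with the C10 allyl carbinol
Product: 17 2-[(4S,5S,6S)-4-[(tert-butyldimethylsilyl)oxy]-1-hydroxy-6-[3-(hydroxymethyl)-2-oxobut-3-en-1-yl]-5,6-dimethylcyclohex-2-en-1-yl]acetaldehyde (both C10 epimers)
Conditions: O3, CH2Cl2, pyridine, −78 °C, Sudan Red 7B end point; then Me2S, −78 °C to rt
Reagents that add atoms: ozone, [O-][O+]=O
Why: Chemoselective ozonolysis; ozone reacts fastest with the electron-rich monosubstituted alkene, the conjugated vinyl ketone and the hindered ring A alkene flanked by two oxygenated carbons being slower, and the dye end point limits over-oxidation.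

Step 11
Reactants: 17 the keto aldehyde
Product: 19 (3S,4S,5S,7S)-3-[(tert-butyldimethylsilyl)oxy]-7,13-dihydroxyeremophila-1,9,11(12)-trien-8-one, via bicyclic ketol 18 (not isolated)
Conditions: cis-2-(pentafluorophenyl)-4,5a,6,10b-tetrahydroindeno[2,1-b][1,2,4]triazolo[4,3-d][1,4]oxazin-2-ium tetrafluoroborate (15 mol %, the enantiomer that gives the 7S ketol), i-Pr2NEt (15 mol %), toluene (0.02 M), rt; then DBU (2 equiv), 40 °C
Reagents that add atoms: none
Why: The triazolylidene adds to the aldehyde and proton transfer gives the hydroxy enamine (acyl anion equivalent), whose carbon C8 attacks the C7 ketone, and release of the carbene leaves ketol 18; DBU then expels the C10 hydroxyl by E1cB elimination across C9–C10 to give the fully conjugated dienone. The closest known reaction type is the carbene-catalysed intramolecular crossed aldehyde–ketone benzoin reaction that gives six-membered cyclic tertiary acyloins. Ring B closes in the 6-exo-trig mode. C7 is set under control of the chiral carbene, reinforced by the C5 quaternary centre, which should place the bulky C11 group equatorial in the chair-like transition state so that the new hydroxyl is cis to the C5 methyl. The step needs 1,2-addition to the ketone in preference to conjugate (Stetter) addition to C12 and to aldol closures; ring size (six against eight atoms), the weak amine base and high dilution should secure this.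

Step 12
Reactants: 19 (3S,4S,5S,7S)-3-[(tert-butyldimethylsilyl)oxy]-7,13-dihydroxyeremophila-1,9,11(12)-trien-8-one
Product: 20 (3S,4S,5S,7S)-13-acetoxy-3-[(tert-butyldimethylsilyl)oxy]-7-hydroxyeremophila-1,9,11(12)-trien-8-one
Conditions: Ac2O (1.2 equiv), pyridine, CH2Cl2, 0 °C
Reagents that add atoms: acetic anhydride, CC(=O)OC(C)=O
Why: Acetylation under pyridine catalysis is selective for the primary allylic C13 hydroxyl because the remaining C7 hydroxyl is tertiary.

Step 13
Reactants: 20 (3S,4S,5S,7S)-13-acetoxy-3-[(tert-butyldimethylsilyl)oxy]-7-hydroxyeremophila-1,9,11(12)-trien-8-one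
Product: 21 (3S,4S,5S,7S)-13-acetoxy-3,7-dihydroxyeremophila-1,9,11(12)-trien-8-one
Conditions: HF·pyridine, THF/pyridine, 0 °C to rt
Reagents that add atoms: none
Why: Fluoride-mediated desilylation with buffered HF cleaves the secondary silyl ether while the acetate, the α-ketol and the dienone should be stable to these mildly acidic conditions.

Step 14
Reactants: 22 (4S)-4-benzyl-3-propanoyl-1,3-oxazolidin-2-one; 23 iodoethane
Product: 24 (4S)-4-benzyl-3-[(2R)-2-methylbutanoyl]-1,3-oxazolidin-2-one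
Conditions: NaN(SiMe3)2, THF, −78 °C; then EtI, −78 to −20 °C
Reagents that add atoms: none
Why: Evans alkylation; the chelated Z sodium enolate is ethylated on the face opposite the benzyl group, which sets the future C6 of the dienoate chain as R.

Step 15
Reactants: 24 (4S)-4-benzyl-3-[(2R)-2-methylbutanoyl]-1,3-oxazolidin-2-one
Product: 25 (2R)-2-methylbutan-1-ol
Conditions: LiBH4, MeOH (1 equiv), Et2O, 0 °C
Reagents that add atoms: none
Why: Reductive cleavage of the imide with LiBH4 gives the primary alcohol without epimerisation and returns the auxiliary.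

Step 16
Reactants: 25 (2R)-2-methylbutan-1-ol; 26 2-(triphenylphosphoranylidene)propanal
Product: 28 (2E,4R)-2,4-dimethylhex-2-enal, via (2R)-2-methylbutanal 27 (not isolated)
Conditions: TEMPO (10 mol %), PhI(OAc)2, CH2Cl2, rt; then 26, toluene, 80 °C
Reagents that add atoms: none
Why: Oxoammonium-catalysed oxidation gives the configurationally labile aldehyde under near-neutral conditions, and the stabilised formyl ylide traps it at once in an E-selective Wittig reaction without loss of the α-stereocentre.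

Step 17
Reactants: 28 (2E,4R)-2,4-dimethylhex-2-enal; 29 ethyl (triphenylphosphoranylidene)acetate
Product: 30 ethyl (2E,4E,6R)-4,6-dimethylocta-2,4-dienoate
Conditions: CH2Cl2, 40 °C
Reagents that add atoms: none
Why: Wittig olefination with the stabilised ester ylide is E-selective and, being free of amine catalysts, avoids dienamine formation that could epimerise the γ-stereocentre.

Step 18
Reactants: 30 ethyl (2E,4E,6R)-4,6-dimethylocta-2,4-dienoate
Product: 31 (2E,4E,6R)-4,6-dimethylocta-2,4-dienoic acid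
Conditions: LiOH, THF/MeOH/H2O, rt; then 1 M HCl
Reagents that add atoms: lithium hydroxide, [Li+].[OH-]
Why: Ester saponification with hydroxide gives the acid; the stereocentre is not acidic under these conditions and the diene geometry should be retained.

Step 19
Reactants: 21 (3S,4S,5S,7S)-13-acetoxy-3,7-dihydroxyeremophila-1,9,11(12)-trien-8-one; 31 (2E,4E,6R)-4,6-dimethylocta-2,4-dienoic acid
Product: 33 (3S,4S,5S,7S)-13-acetoxy-7-hydroxy-8-oxoeremophila-1,9,11(12)-trien-3-yl (2E,4E,6R)-4,6-dimethylocta-2,4-dienoate (CNP0160850.1), via mixed anhydride 32 (not isolated)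
Conditions: 2,4,6-trichlorobenzoyl chloride, Et3N, THF, rt; then 21, DMAP, toluene, rt
Reagents that add atoms: none
Why: Yamaguchi esterification through the mixed anhydride acylates the secondary allylic C3 hydroxyl, the tertiary C7 hydroxyl being unreactive, and touches no stereocentre.

**Compound list**

1 | 1,4-dioxaspiro[4.5]dec-6-en-8-one | O=C1C=CC2(CC1)OCCO2 | starting material
2 | (8S)-1,4-dioxaspiro[4.5]dec-6-en-8-ol | O[C@@H]1C=CC2(CC1)OCCO2 | intermediate
3 | tert-butyl[(8S)-1,4-dioxaspiro[4.5]dec-6-en-8-yloxy]dimethylsilane | CC(C)(C)[Si](C)(C)O[C@@H]1C=CC2(CC1)OCCO2 | intermediate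
4 | (4S)-4-[(tert-butyldimethylsilyl)oxy]cyclohex-2-en-1-one | O=C1C=C[C@@H](O[Si](C)(C)C(C)(C)C)CC1 | intermediate
5 | (4S)-4-[(tert-butyldimethylsilyl)oxy]-2-iodocyclohex-2-en-1-one | O=C1C(I)=C[C@@H](O[Si](C)(C)C(C)(C)C)CC1 | intermediate
6 | (4S)-4-[(tert-butyldimethylsilyl)oxy]-2-methylcyclohex-2-en-1-one | CC1=C[C@@H](O[Si](C)(C)C(C)(C)C)CCC1=O | intermediate
7 | 2-bromo-N-methoxy-N-methylacetamide | CON(C)C(=O)CBr | starting material
8 | lithium (3S,4S)-4-[(tert-butyldimethylsilyl)oxy]-2,3-dimethylcyclohex-1-en-1-olate | [Li]OC1=C(C)[C@H](C)[C@@H](O[Si](C)(C)C(C)(C)C)CC1 | intermediate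
9 | 2-[(1S,2S,3S)-3-[(tert-butyldimethylsilyl)oxy]-1,2-dimethyl-6-oxocyclohexyl]-N-methoxy-N-methylacetamide | CON(C)C(=O)C[C@]1(C)C(=O)CC[C@H](O[Si](C)(C)C(C)(C)C)[C@H]1C | intermediate
10 | 2-[(1S,5S,6S)-5-[(tert-butyldimethylsilyl)oxy]-1,6-dimethyl-2-[(trimethylsilyl)oxy]cyclohex-2-en-1-yl]-N-methoxy-N-methylacetamide | CON(C)C(=O)C[C@]1(C)C(O[Si](C)(C)C)=CC[C@H](O[Si](C)(C)C(C)(C)C)[C@H]1C | intermediate
11 | 2-[(1S,2S,3S)-3-[(tert-butyldimethylsilyl)oxy]-1,2-dimethyl-6-oxocyclohex-4-en-1-yl]-N-methoxy-N-methylacetamide | CON(C)C(=O)C[C@]1(C)C(=O)C=C[C@H](O[Si](C)(C)C(C)(C)C)[C@H]1C | intermediate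
12 | 3-bromoprop-1-ene | C=CCBr | starting material
13 | 2-[(1S,5S,6S)-5-[(tert-butyldimethylsilyl)oxy]-2-hydroxy-1,6-dimethyl-2-(prop-2-en-1-yl)cyclohex-3-en-1-yl]-N-methoxy-N-methylacetamide (C10 epimers) | CON(C)C(=O)C[C@]1(C)C(O)(CC=C)C=C[C@H](O[Si](C)(C)C(C)(C)C)[C@H]1C | intermediate
14 | 2-bromoprop-2-en-1-ol | OCC(Br)=C | starting material
15 | lithium 2-lithioprop-2-en-1-olate | [Li]OCC([Li])=C | intermediate
16 | 1-[(1S,5S,6S)-5-[(tert-butyldimethylsilyl)oxy]-2-hydroxy-1,6-dimethyl-2-(prop-2-en-1-yl)cyclohex-3-en-1-yl]-3-(hydroxymethyl)but-3-en-2-one (C10 epimers) | C=C(CO)C(=O)C[C@]1(C)C(O)(CC=C)C=C[C@H](O[Si](C)(C)C(C)(C)C)[C@H]1C | intermediate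
17 | 2-[(4S,5S,6S)-4-[(tert-butyldimethylsilyl)oxy]-1-hydroxy-6-[3-(hydroxymethyl)-2-oxobut-3-en-1-yl]-5,6-dimethylcyclohex-2-en-1-yl]acetaldehyde (C10 epimers) | C=C(CO)C(=O)C[C@]1(C)C(O)(CC=O)C=C[C@H](O[Si](C)(C)C(C)(C)C)[C@H]1C | intermediate
18 | (3S,4S,5S,7S)-3-[(tert-butyldimethylsilyl)oxy]-7,10,13-trihydroxyeremophila-1,11(12)-dien-8-one (C10 epimers) | C=C(CO)[C@@]1(O)C[C@]2(C)C(O)(CC1=O)C=C[C@H](O[Si](C)(C)C(C)(C)C)[C@H]2C | intermediate
19 | (3S,4S,5S,7S)-3-[(tert-butyldimethylsilyl)oxy]-7,13-dihydroxyeremophila-1,9,11(12)-trien-8-one | C=C(CO)[C@@]1(O)C[C@]2(C)C(=CC1=O)C=C[C@H](O[Si](C)(C)C(C)(C)C)[C@H]2C | intermediate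
20 | (3S,4S,5S,7S)-13-acetoxy-3-[(tert-butyldimethylsilyl)oxy]-7-hydroxyeremophila-1,9,11(12)-trien-8-one | C=C(COC(C)=O)[C@@]1(O)C[C@]2(C)C(=CC1=O)C=C[C@H](O[Si](C)(C)C(C)(C)C)[C@H]2C | intermediate
21 | (3S,4S,5S,7S)-13-acetoxy-3,7-dihydroxyeremophila-1,9,11(12)-trien-8-one | C=C(COC(C)=O)[C@@]1(O)C[C@]2(C)C(=CC1=O)C=C[C@H](O)[C@H]2C | intermediate
22 | (4S)-4-benzyl-3-propanoyl-1,3-oxazolidin-2-one | CCC(=O)N1[C@@H](Cc2ccccc2)COC1=O | starting material
23 | iodoethane | CCI | starting material
24 | (4S)-4-benzyl-3-[(2R)-2-methylbutanoyl]-1,3-oxazolidin-2-one | CC[C@@H](C)C(=O)N1[C@@H](Cc2ccccc2)COC1=O | intermediate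
25 | (2R)-2-methylbutan-1-ol | CC[C@@H](C)CO | intermediate
26 | 2-(triphenylphosphoranylidene)propanal | CC(C=O)=P(c1ccccc1)(c1ccccc1)c1ccccc1 | starting material
27 | (2R)-2-methylbutanal | CC[C@@H](C)C=O | intermediate
28 | (2E,4R)-2,4-dimethylhex-2-enal | O=C/C(C)=C/[C@H](C)CC | intermediate
29 | ethyl (triphenylphosphoranylidene)acetate | CCOC(=O)C=P(c1ccccc1)(c1ccccc1)c1ccccc1 | starting material
30 | ethyl (2E,4E,6R)-4,6-dimethylocta-2,4-dienoate | CCOC(=O)/C=C/C(C)=C/[C@H](C)CC | intermediate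
31 | (2E,4E,6R)-4,6-dimethylocta-2,4-dienoic acid | OC(=O)/C=C/C(C)=C/[C@H](C)CC | intermediate
32 | (2E,4E,6R)-4,6-dimethylocta-2,4-dienoic 2,4,6-trichlorobenzoic anhydride | O=C(OC(=O)/C=C/C(C)=C/[C@H](C)CC)c1c(Cl)cc(Cl)cc1Cl | intermediate
33 | (3S,4S,5S,7S)-13-acetoxy-7-hydroxy-8-oxoeremophila-1,9,11(12)-trien-3-yl (2E,4E,6R)-4,6-dimethylocta-2,4-dienoate | C=C(COC(C)=O)[C@@]1(O)C[C@]2(C)C(=CC1=O)C=C[C@H](OC(=O)/C=C/C(C)=C/[C@H](C)CC)[C@H]2C | target

**Totals and risks**

Total step count: 19. Longest linear sequence: 14 steps (steps 1 to 13, then step 19).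

The three steps most likely to fail:

Step 11. The carbene may add in conjugate fashion to the hydroxymethyl vinyl ketone and trigger oligomerisation, the β-hydroxy aldehyde may fragment by retro-aldol reaction before ring closure, or facial selectivity at the C7 ketone may be poor. The fallback sets out from 13 and returns at 19; it moves the C13 oxidation behind the ring closure. Isopropenylmagnesium bromide (THF, 0 °C) converts the Weinreb amide of 13 into 1-[(1S,5S,6S)-5-[(tert-butyldimethylsilyl)oxy]-2-hydroxy-1,6-dimethyl-2-(prop-2-en-1-yl)cyclohex-3-en-1-yl]-3-methylbut-3-en-2-one F1. Ozonolysis as in step 10 gives 2-[(4S,5S,6S)-4-[(tert-butyldimethylsilyl)oxy]-1-hydroxy-5,6-dimethyl-6-(3-methyl-2-oxobut-3-en-1-yl)cyclohex-2-en-1-yl]acetaldehyde F2. The carbene-catalysed benzoin closure of step 11, now on a less electrophilic vinyl ketone with no free primary hydroxyl, gives (3S,4S,5S,7S)-3-[(tert-butyldimethylsilyl)oxy]-7,10-dihydroxyeremophila-1,11(12)-dien-8-one F3, which is dehydrated in the flask with DBU to (3S,4S,5S,7S)-3-[(tert-butyldimethylsilyl)oxy]-7-hydroxyeremophila-1,9,11(12)-trien-8-one F4. Allylic oxidation of the isopropenyl methyl with SeO2 (catalytic) and t-BuOOH in CH2Cl2 then gives 19.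

Step 10. Over-oxidation may occur if ozone also attacks the ring A alkene or the vinyl ketone. The fallback sets out from 11 and returns at 17; it introduces C8 and C9 as an alkyne, so no alkene has to be cleaved. Ethynylmagnesium bromide with CeCl3 (THF, −78 °C) adds to the ketone of 11 to give 2-[(1S,5S,6S)-5-[(tert-butyldimethylsilyl)oxy]-2-ethynyl-2-hydroxy-1,6-dimethylcyclohex-3-en-1-yl]-N-methoxy-N-methylacetamide F5. Reagent 15 converts the Weinreb amide as in step 9 into 1-[(1S,5S,6S)-5-[(tert-butyldimethylsilyl)oxy]-2-ethynyl-2-hydroxy-1,6-dimethylcyclohex-3-en-1-yl]-3-(hydroxymethyl)but-3-en-2-one F6. Anti-Markovnikov hydration of the terminal alkyne (CpRu(MeCN)3PF6, 5,5'-bis(trifluoromethyl)-2,2'-bipyridine, NMP/H2O, rt) then gives 17.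

Step 6. Alkylation of the cuprate-derived enolate by the α-bromo amide may be slow or lost to proton transfer, and the trans selectivity may erode. The fallback sets out from 6 and returns at 9; it uses the most reactive electrophile and adjusts the oxidation level afterwards. The same cuprate addition gives enolate 8, which is trapped with allyl bromide and HMPA to give (2S,3S,4S)-4-[(tert-butyldimethylsilyl)oxy]-2,3-dimethyl-2-(prop-2-en-1-yl)cyclohexan-1-one F7. Oxidative cleavage of the terminal alkene (RuCl3 catalytic, NaIO4, MeCN/EtOAc/H2O) gives 2-[(1S,2S,3S)-3-[(tert-butyldimethylsilyl)oxy]-1,2-dimethyl-6-oxocyclohexyl]acetic acid F8. Amide formation with N,O-dimethylhydroxylamine hydrochloride, EDC·HCl and i-Pr2NEt then gives 9.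

Further compounds
F1 | step 11 | 1-[(1S,5S,6S)-5-[(tert-butyldimethylsilyl)oxy]-2-hydroxy-1,6-dimethyl-2-(prop-2-en-1-yl)cyclohex-3-en-1-yl]-3-methylbut-3-en-2-one | C=C(C)C(=O)C[C@]1(C)C(O)(CC=C)C=C[C@H](O[Si](C)(C)C(C)(C)C)[C@H]1C
F2 | step 11 | 2-[(4S,5S,6S)-4-[(tert-butyldimethylsilyl)oxy]-1-hydroxy-5,6-dimethyl-6-(3-methyl-2-oxobut-3-en-1-yl)cyclohex-2-en-1-yl]acetaldehyde | C=C(C)C(=O)C[C@]1(C)C(O)(CC=O)C=C[C@H](O[Si](C)(C)C(C)(C)C)[C@H]1C
F3 | step 11 | (3S,4S,5S,7S)-3-[(tert-butyldimethylsilyl)oxy]-7,10-dihydroxyeremophila-1,11(12)-dien-8-one | C=C(C)[C@@]1(O)C[C@]2(C)C(O)(CC1=O)C=C[C@H](O[Si](C)(C)C(C)(C)C)[C@H]2C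
F4 | step 11 | (3S,4S,5S,7S)-3-[(tert-butyldimethylsilyl)oxy]-7-hydroxyeremophila-1,9,11(12)-trien-8-one | C=C(C)[C@@]1(O)C[C@]2(C)C(=CC1=O)C=C[C@H](O[Si](C)(C)C(C)(C)C)[C@H]2C
F5 | step 10 | 2-[(1S,5S,6S)-5-[(tert-butyldimethylsilyl)oxy]-2-ethynyl-2-hydroxy-1,6-dimethylcyclohex-3-en-1-yl]-N-methoxy-N-methylacetamide | CON(C)C(=O)C[C@]1(C)C(O)(C#C)C=C[C@H](O[Si](C)(C)C(C)(C)C)[C@H]1C
F6 | step 10 | 1-[(1S,5S,6S)-5-[(tert-butyldimethylsilyl)oxy]-2-ethynyl-2-hydroxy-1,6-dimethylcyclohex-3-en-1-yl]-3-(hydroxymethyl)but-3-en-2-one | C=C(CO)C(=O)C[C@]1(C)C(O)(C#C)C=C[C@H](O[Si](C)(C)C(C)(C)C)[C@H]1C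
F7 | step 6 | (2S,3S,4S)-4-[(tert-butyldimethylsilyl)oxy]-2,3-dimethyl-2-(prop-2-en-1-yl)cyclohexan-1-one | C=CC[C@]1(C)C(=O)CC[C@H](O[Si](C)(C)C(C)(C)C)[C@H]1C
F8 | step 6 | 2-[(1S,2S,3S)-3-[(tert-butyldimethylsilyl)oxy]-1,2-dimethyl-6-oxocyclohexyl]acetic acid | OC(=O)C[C@]1(C)C(=O)CC[C@H](O[Si](C)(C)C(C)(C)C)[C@H]1C
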